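Remark on the chemistry: ring A is numbered from its carboxyl-bearing carbon (C1) and ring B from its ester-bearing carbon (C1). The target has no stereocentre, so no configuration has to be set.

## Analysis of the target

The target is a depside: two benzene rings joined by a single aryl ester, with no further ring and no stereocentre. Ring A is the acyl part and is hexasubstituted: C1 carries the ester carbonyl, C2 and C4 hydroxyls, C3 and C5 formyl groups, C6 a methyl. Ring B is the phenolic part and is also hexasubstituted: C1 carries CO2Me, C2 a methoxy group, C3, C5 and C6 methyls, and C4 the ester oxygen. The sensitive groups are the two aromatic aldehydes (Cannizzaro reaction, condensation with amines, over-oxidation), the two acidic chelated phenols, and the two esters. The central difficulty is the ester itself. Its acyl carbon sits between ring A C2–O and the C6 methyl, and its oxygen sits on ring B C4 between the C3 and C5 methyls, so an acyl substitution has to pass through a very crowded tetrahedral intermediate. Two further problems are that ring B carries two different oxygens (a methyl ether at C2, an ester at C4) and that ring A needs two formyl groups on a ring already deactivated by a carboxyl group. The strategy rests on the bond between ring B C4 and the ester oxygen. Because both neighbours of ring B C4 are methyl groups, an aryl group bound to trivalent iodine through this carbon is predisposed to ligand coupling. The bond is therefore made from the ring A carboxylate oxygen to ring B C4, not from a ring B phenol to the ring A acyl carbon.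

## Retrosynthetic reasoning

**Unmasking the phenols.** The target 17 is traced back to its bis(methoxymethyl) ether 16. Only two acetal C–O bonds are cut in the last step. Methoxymethyl ethers are chosen because aqueous protic acid removes them and leaves the hindered aryl ester, the methyl ester and the aldehydes alone. Lewis-acid dealkylation, as needed for methyl or benzyl ethers, would also attack the ring B methoxy group ortho to its ester.

**The aryl–oxygen bond.** In 16 the bond between ring B C4 and the ester oxygen is cut, not the acyl C–O bond. This gives the ring A acid 14 and the ring B aryl(2,4,6-trimethoxyphenyl)iodonium tosylate 9. The reason for cutting here is steric: an acylation would bring a di-ortho-substituted acyl carbon and a di-ortho-methylated phenol together, whereas in the chosen direction the nucleophile is a carboxylate oxygen that lies outside the crowded region of ring A. The two methyls next to ring B C4 then help, because ortho substituents accelerate ligand coupling at trivalent iodine. A second gain is that the C4 oxygen comes from the acid, so ring B never has to carry two oxygens that must be told apart. The forward reaction has to deliver the ring B aryl group and not the trimethoxyphenyl group, and it has to arylate only the carboxylate. This is why the ring A phenols are masked in 14.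

**The iodonium salt.** In 9 the bond between iodine and the trimethoxyphenyl ring is cut, giving the ring B iodide 6 and 1,3,5-trimethoxybenzene 7. Forward, 6 is oxidised to trivalent iodine and the activated species 8 is attacked by 7. Compound 7 has three equivalent ring C–H positions, so there is no regiochemistry to control. Compound 6 has no ring C–H at all, so it cannot condense with itself.

**The C4–iodine bond.** Iodide 6 is traced back to methyl 2-methoxy-3,5,6-trimethylbenzoate 5 by cutting the C4–I bond. C4 is the only unsubstituted ring carbon of 5, so an electrophilic iodination can give only one regioisomer. This replaces a longer nitration, reduction and diazotisation sequence by one step.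

**The ring B carbon skeleton.** In 5 the bond between ring B C1 and the ester carbon is cut, leading through the aryllithium 4 to the bromoanisole 3. Compound 3 comes from the bromophenol 2 by O-methylation, and 2 from commercially available 2,4,5-trimethylphenol 1 by bromination at the only free ortho position. All three methyls and the oxygen of 1 are already in the right places, so ring B needs no ring construction.

**The ring A acid.** Acid 14 is traced back to its allyl ester 13, then to the free bisphenol 12, then to allyl orsellinate 11, and finally to orsellinic acid 10. The two formyl C–C bonds at C3 and C5 are cut together: these are the only free positions of 11 and each is ortho or para to both hydroxyls, so a double formylation converges on one product. The carboxyl group has to be an ester during the formylation, because the free β-resorcylic acid 10 decarboxylates in hot acid. The allyl ester is chosen because it can later be removed under neutral conditions at the allyl carbon. A base-mediated saponification at the hindered acyl carbon would endanger the two aldehydes.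

## Alternatives that were turned down

**Alternative 1:** Ring B would be disconnected at its C1–C6 bond to the open-chain methyl 4,6-dimethyl-3,5,7-trioxooctanoate (A2). Forward, the C2 enolate of A2 adds to the C7 ketone, and dehydration with enolisation gives methyl 2,4-dihydroxy-3,5,6-trimethylbenzoate (A1).
- In its favour: one closure assembles the whole hexasubstituted ring with all three methyls, the ring oxygen at C4 is present from the start, and no halogen or iodine chemistry is needed. On bonds formed per step for ring B it is stronger than the chosen route.
- Against it: A2 is an enolisable triketo ester with two epimerisable methyl-bearing carbons. It can also close by a Claisen-type attack of C6 on the ester, by O-cyclisation to pyranones, or by aldol reactions of the other enolates, and nothing in the chain favours the wanted mode. A1 then has two free phenols, and the one that must be methylated (C2, chelated to the ester) is the less reactive, so a protection sequence is needed.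
- Comparison: the C4 hydroxyl of A1 still has to be acylated by the hindered ring A acid, so the main problem of the target is left untouched. The chosen strategy buys the ring B substitution pattern in 1 and spends its effort on the ester bond.

**Alternative 2:** Ring A would be disconnected at its C1–C2 and C5–C6 bonds. The ester is made first, as methyl 4-(but-2-ynoyloxy)-2-methoxy-3,5,6-trimethylbenzoate (A3). A Diels–Alder reaction of A3 with 1-methoxy-1,3-bis(trimethylsilyloxy)buta-1,3-diene (A4), followed by loss of methanol and of the silyl groups, gives methyl 4-(2,4-dihydroxy-6-methylbenzoyloxy)-2-methoxy-3,5,6-trimethylbenzoate (A5).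
- In its favour: the ester bond is formed with a slender linear acyl group, and the crowding at the acyl carbon appears only when ring A grows around it. The polarisation of A4 and A3 matches the required orientation, and no protecting group is needed in the key step. On avoiding the hindered acylation it is at least as strong as the chosen strategy.
- Against it: an internal ynoate with a methyl on its β-carbon is a sluggish dienophile, and A4 is easily hydrolysed. A5 lacks both formyl groups, so the double formylation would have to be done in hot acid on the finished depside. A3 also requires the C4-hydroxy form of ring B, which brings back the differentiation of the two ring B oxygens.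
- Comparison: the chosen strategy formylates a simple monocyclic ester, where failure costs little, and brings the complete ring A into one convergent step.

**Alternative 3:** Ring B would be disconnected at its C2–C3 and C4–C5 bonds. Methyl 3-methoxy-5,6-dimethyl-2-oxo-2H-pyran-4-carboxylate (A6) reacts as a diene with 1-(triisopropylsilyloxy)propyne (A7), and the bridged adduct loses CO2 to give methyl 2-methoxy-3,5,6-trimethyl-4-(triisopropylsilyloxy)benzoate (A8).
- In its favour: the C4 oxygen arrives already differentiated from the C2 methoxy group, and the loss of CO2 makes the aromatisation irreversible. On differentiating the two ring B oxygens it is stronger than a route through a free resorcinol.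
- Against it: the orientation is not secured. The lactone carbonyl of A6 makes pyrone C6 the electrophilic terminus, which would join the nucleophilic methyl-bearing carbon of A7 to the wrong end and place the silyloxy group next to the methoxy carbon. The C4 ester favours the wanted sense, but the methoxy donor on C3 opposes it. A6 is a fully substituted, slow diene that needs its own synthesis, and A7 is sensitive.
- Comparison: desilylation of A8 only exposes the hindered C4 hydroxyl, so the difficult acylation remains. The chosen strategy reaches a single ring B regioisomer by construction, since 5 has only one ring C–H, and never needs that hydroxyl.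

Key step: step 10

## Route

Step 1
Reactants: 1 2,4,5-trimethylphenol
Product: 2 2-bromo-3,4,6-trimethylphenol
Conditions: Br2 (1.0 equiv), CH2Cl2, 0 °C
Reagents that add atoms: bromine, BrBr
Why: Electrophilic aromatic bromination; the hydroxyl directs to its only free ortho position, the para position is blocked by a methyl and the other free carbon is meta to the hydroxyl.

Step 2
Reactants: 2 2-bromo-3,4,6-trimethylphenol
Product: 3 2-bromo-1-methoxy-3,4,6-trimethylbenzene
Conditions: MeI, K2CO3, DMF, 40 °C
Reagents that add atoms: iodomethane, CI
Why: Williamson ether synthesis; the phenoxide between bromine and methyl is still readily alkylated by the small electrophile in a dipolar aprotic solvent.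

Step 3
Reactants: 3 2-bromo-1-methoxy-3,4,6-trimethylbenzene
Product: 5 methyl 2-methoxy-3,5,6-trimethylbenzoate, via (2-methoxy-3,5,6-trimethylphenyl)lithium 4 (not isolated)
Conditions: n-BuLi, THF, −78 °C; then ClCO2Me (excess), −78 °C → rt
Reagents that add atoms: methyl chloroformate, COC(=O)Cl
Why: Bromine–lithium exchange with n-BuLi (which supplies the lithium of 4) is faster than benzylic deprotonation at −78 °C. Acylation of the di-ortho-substituted aryllithium stops at the ester because the hindered product resists a second addition.

Step 4
Reactants: 5 methyl 2-methoxy-3,5,6-trimethylbenzoate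
Product: 6 methyl 4-iodo-2-methoxy-3,5,6-trimethylbenzoate
Conditions: NIS, TFA, 0 °C → rt, dark
Reagents that add atoms: N-iodosuccinimide, O=C1CCC(=O)N1I
Why: Electrophilic aromatic iodination with acid-activated N-iodosuccinimide; ring B C4 is the only unsubstituted ring carbon, is activated by two ortho methyls, and is only weakly deactivated by the ester, which is twisted out of conjugation by its two ortho substituents.

Step 5
Reactants: 6 methyl 4-iodo-2-methoxy-3,5,6-trimethylbenzoate; 7 1,3,5-trimethoxybenzene
Product: 9 [4-(methoxycarbonyl)-3-methoxy-2,5,6-trimethylphenyl](2,4,6-trimethoxyphenyl)iodonium tosylate, via the aryl(hydroxy)(tosyloxy)iodane 8 (not isolated)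
Conditions: mCPBA, TsOH·H2O, MeCN, 77 °C; then 7, 77 °C → rt; precipitation with Et2O
Reagents that add atoms: p-toluenesulfonic acid monohydrate, Cc1ccc(S(=O)(=O)O)cc1.O
Why: One-pot synthesis of an unsymmetrical diaryliodonium salt: mCPBA oxidises the iodide to trivalent iodine (its oxygen sits on iodine in 8 and leaves as water), and electrophilic aromatic substitution on 7 forms the second C–I bond. Compound 7 has three equivalent C–H positions and 6 has no ring C–H, so only one salt can form.

Step 6
Reactants: 10 orsellinic acid (2,4-dihydroxy-6-methylbenzoic acid)
Product: 11 allyl 2,4-dihydroxy-6-methylbenzoate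
Conditions: allyl bromide, KHCO3, DMF, rt
Reagents that add atoms: allyl bromide, C=CCBr
Why: Chemoselective SN2 alkylation of the carboxylate; KHCO3 deprotonates only the carboxylic acid, so the phenols stay free, and room temperature avoids decarboxylation of the β-resorcylic acid.

Step 7
Reactants: 11 allyl 2,4-dihydroxy-6-methylbenzoate
Product: 12 allyl 3,5-diformyl-2,4-dihydroxy-6-methylbenzoate
Conditions: hexamethylenetetramine (excess), TFA, 90 °C; then 3 M HCl (aq), 60 °C
Reagents that add atoms: hexamethylenetetramine, C1N2CN3CN1CN(C2)C3; water, O
Why: Double Duff reaction; C3 and C5 are the only free ring positions and each is ortho or para to both hydroxyls, so exhaustive formylation gives one product whichever carbon reacts first. The aminomethyl stage formed before hydrolysis deactivates the ring less than a formyl group, which allows the second substitution.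

Step 8
Reactants: 12 allyl 3,5-diformyl-2,4-dihydroxy-6-methylbenzoate
Product: 13 allyl 3,5-diformyl-2,4-bis(methoxymethoxy)-6-methylbenzoate
Conditions: MOMCl, i-Pr2NEt, CH2Cl2, 0 °C → reflux
Reagents that add atoms: chloromethyl methyl ether, COCCl
Why: O-alkylation of the phenols with an α-chloro ether; the acidic, chelated phenoxides are weak nucleophiles, but the electrophile reacts through an oxocarbenium-like transition state, and the aldehydes and the ester are not touched by the tertiary amine.

Step 9
Reactants: 13 allyl 3,5-diformyl-2,4-bis(methoxymethoxy)-6-methylbenzoate
Product: 14 3,5-diformyl-2,4-bis(methoxymethoxy)-6-methylbenzoic acid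
Conditions: Pd(PPh3)4 (5 mol %), 4-MeC6H4SO2Na, THF/MeOH, rt; then cold dilute HCl to pH 3, EtOAc
Reagents that add atoms: none
Why: Tsuji–Trost deallylation; zerovalent palladium ionises the allyl ester at the allyl carbon, far from the hindered acyl carbon, and the sulfinate traps the allyl palladium complex as a sulfone. The neutral conditions spare the acetals and aldehydes, and a sulfinate scavenger avoids the imine formation an amine would cause.

Step 10
Reactants: 14 3,5-diformyl-2,4-bis(methoxymethoxy)-6-methylbenzoic acid; 9 [4-(methoxycarbonyl)-3-methoxy-2,5,6-trimethylphenyl](2,4,6-trimethoxyphenyl)iodonium tosylate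
Product: 16 methyl 4-[3,5-diformyl-2,4-bis(methoxymethoxy)-6-methylbenzoyloxy]-2-methoxy-3,5,6-trimethylbenzoate, via the aryl(carboxylato)(trimethoxyphenyl)iodane 15 (not isolated)
Conditions: Cs2CO3, toluene, 4 Å MS, rt; then 9, 110 °C
Reagents that add atoms: none
Why: Cs2CO3 converts 14 into its caesium carboxylate, which displaces tosylate on the trivalent iodine of 9 to give the T-shaped iodane 15. Ligand coupling then joins the carboxylate oxygen to the ipso carbon of ring B (C4) through a three-centre transition state, while iodine is reduced to monovalent iodine and leaves as 2-iodo-1,3,5-trimethoxybenzene. The closest known reaction type is the metal-free O-arylation of carboxylic acids with diaryliodonium salts, including unsymmetrical aryl(2,4,6-trimethoxyphenyl) salts. One carbon–oxygen bond is formed; no ring closes and no stereocentre is created. The selectivity needed is chemoselective aryl transfer: the three methoxy donors make the ipso carbon of the trimethoxyphenyl group electron-rich and a poor acceptor, whereas ring B C4 is para to an ester and flanked by two methyls, whose steric pressure is relieved in the coupling transition state and which favour the reactive equatorial site on iodine. The attacking oxygen lies outside the crowded region of ring A, so the hindrance that blocks acyl substitution matters little here. Only the carboxylate can be arylated because both ring A phenols are methoxymethyl ethers; the aldehydes and acetals are inert to carbonate in toluene, and neither aryl group on iodine has an ortho hydrogen, which excludes an aryne pathway.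

Step 11
Reactants: 16 methyl 4-[3,5-diformyl-2,4-bis(methoxymethoxy)-6-methylbenzoyloxy]-2-methoxy-3,5,6-trimethylbenzoate
Product: 17 methyl 4-(3,5-diformyl-2,4-dihydroxy-6-methylbenzoyloxy)-2-methoxy-3,5,6-trimethylbenzoate (the target)
Conditions: 3 M HCl (aq), THF, 40 °C
Reagents that add atoms: none
Why: Acid-catalysed acetal hydrolysis; methoxymethyl ethers ortho to carbonyl groups cleave readily, while the doubly ortho-substituted aryl ester and the hindered methyl ester resist aqueous acid. Both rings are fully substituted, so the released formaldehyde cannot attack them.

## Compound list

1 | 2,4,5-trimethylphenol | Cc1cc(C)c(O)cc1C | starting material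
2 | 2-bromo-3,4,6-trimethylphenol | Cc1cc(C)c(O)c(Br)c1C | intermediate
3 | 2-bromo-1-methoxy-3,4,6-trimethylbenzene | COc1c(C)cc(C)c(C)c1Br | intermediate
4 | (2-methoxy-3,5,6-trimethylphenyl)lithium | [Li]c1c(C)c(C)cc(C)c1OC | intermediate
5 | methyl 2-methoxy-3,5,6-trimethylbenzoate | COC(=O)c1c(C)c(C)cc(C)c1OC | intermediate
6 | methyl 4-iodo-2-methoxy-3,5,6-trimethylbenzoate | COC(=O)c1c(C)c(C)c(I)c(C)c1OC | intermediate
7 | 1,3,5-trimethoxybenzene | COc1cc(OC)cc(OC)c1 | starting material
8 | methyl 4-[hydroxy(tosyloxy)iodanyl]-2-methoxy-3,5,6-trimethylbenzoate | COC(=O)c1c(C)c(C)c(I(O)OS(=O)(=O)c2ccc(C)cc2)c(C)c1OC | intermediate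
9 | [4-(methoxycarbonyl)-3-methoxy-2,5,6-trimethylphenyl](2,4,6-trimethoxyphenyl)iodonium tosylate | COC(=O)c1c(C)c(C)c([I+]c2c(OC)cc(OC)cc2OC)c(C)c1OC.Cc1ccc(S(=O)(=O)[O-])cc1 | intermediate
10 | orsellinic acid (2,4-dihydroxy-6-methylbenzoic acid) | Cc1cc(O)cc(O)c1C(=O)O | starting material
11 | allyl 2,4-dihydroxy-6-methylbenzoate | C=CCOC(=O)c1c(C)cc(O)cc1O | intermediate
12 | allyl 3,5-diformyl-2,4-dihydroxy-6-methylbenzoate | C=CCOC(=O)c1c(C)c(C=O)c(O)c(C=O)c1O | intermediate
13 | allyl 3,5-diformyl-2,4-bis(methoxymethoxy)-6-methylbenzoate | C=CCOC(=O)c1c(C)c(C=O)c(OCOC)c(C=O)c1OCOC | intermediate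
14 | 3,5-diformyl-2,4-bis(methoxymethoxy)-6-methylbenzoic acid | Cc1c(C(=O)O)c(OCOC)c(C=O)c(OCOC)c1C=O | intermediate
15 | [3,5-diformyl-2,4-bis(methoxymethoxy)-6-methylbenzoyloxy][4-(methoxycarbonyl)-3-methoxy-2,5,6-trimethylphenyl](2,4,6-trimethoxyphenyl)iodane | COC(=O)c1c(C)c(C)c(I(OC(=O)c2c(C)c(C=O)c(OCOC)c(C=O)c2OCOC)c2c(OC)cc(OC)cc2OC)c(C)c1OC | intermediate
16 | methyl 4-[3,5-diformyl-2,4-bis(methoxymethoxy)-6-methylbenzoyloxy]-2-methoxy-3,5,6-trimethylbenzoate | COC(=O)c1c(C)c(C)c(OC(=O)c2c(C)c(C=O)c(OCOC)c(C=O)c2OCOC)c(C)c1OC | intermediate
17 | methyl 4-(3,5-diformyl-2,4-dihydroxy-6-methylbenzoyloxy)-2-methoxy-3,5,6-trimethylbenzoate | COC(=O)c1c(C)c(C)c(OC(=O)c2c(C)c(C=O)c(O)c(C=O)c2O)c(C)c1OC | target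

## Step count and least certain steps

Total step count: 11. Longest linear sequence: 7 steps (steps 1 to 5, 10 and 11). The ring A branch (steps 6 to 9) joins at step 10.

**Step 10 (key step).** The most likely failure is transfer of the wrong aryl group, or thermal breakdown of the salt (for example coupling with tosylate) before the carboxylate couples. Both aryl groups on iodine carry two ortho substituents, and the ring A carboxylate is a weak donor. The fallback gives up the aryl–oxygen bond formation and forms the acyl–oxygen bond under the most forcing acylation conditions. It sets out from 6 and 14 and comes back at 16. Iodine–magnesium exchange on 6 with i-PrMgCl·LiCl in THF at −20 °C would give [4-(methoxycarbonyl)-3-methoxy-2,5,6-trimethylphenyl]magnesium chloride F1. Trapping with B(OMe)3 would give dimethyl [4-(methoxycarbonyl)-3-methoxy-2,5,6-trimethylphenyl]boronate F2, and oxidation with H2O2 and aqueous NaOH would give methyl 4-hydroxy-2-methoxy-3,5,6-trimethylbenzoate F3. Acid 14 would be converted under neutral conditions with 1-chloro-N,N,2-trimethylprop-1-en-1-amine into 3,5-diformyl-2,4-bis(methoxymethoxy)-6-methylbenzoyl chloride F4. Acylation of the sodium phenoxide of F3 (NaH, THF) with F4 should then give 16.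

**Step 7.** The reaction may stall after the first formylation, because a formyl group deactivates the ring, and the allyl group may be attacked by hot TFA. The fallback introduces both carbons as aminomethyl groups, which do not deactivate the ring, and oxidises them afterwards. It sets out from 11 and comes back at 12. A double Mannich reaction of 11 with formaldehyde and morpholine in ethanol would give allyl 2,4-dihydroxy-6-methyl-3,5-bis(morpholin-4-ylmethyl)benzoate F5. A Sommelet-type oxidation of F5 with hexamethylenetetramine in hot aqueous acetic acid should then give 12.

**Step 4.** Substitution may be slow at a carbon flanked by two methyls and para to an ester, and forcing conditions may bring benzylic iodination or oxidation of the methyl groups. The fallback installs the iodine through nitrogen. It sets out from 5 and comes back at 6. Nitration with HNO3 in H2SO4 at 0 °C would give methyl 2-methoxy-3,5,6-trimethyl-4-nitrobenzoate F6. Hydrogenation over Pd/C would give methyl 4-amino-2-methoxy-3,5,6-trimethylbenzoate F7. Diazotisation with NaNO2 and TsOH·H2O in aqueous MeCN would give 4-(methoxycarbonyl)-3-methoxy-2,5,6-trimethylbenzenediazonium tosylate F8, which on addition of KI (Sandmeyer-type iodination) should give 6.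

**Step 5.** Oxidation of the hindered, ester-bearing iodide may be incomplete, or the tetra-ortho-substituted salt may undergo premature ligand coupling with tosylate at 77 °C. The fallback separates oxidation from salt formation and forms the salt at room temperature. It sets out from 6 and comes back at 9. Oxidation of 6 with NaBO3·4H2O in acetic acid at 45 °C would give, after isolation, methyl 4-(diacetoxyiodanyl)-2-methoxy-3,5,6-trimethylbenzoate F9. Condensation of F9 with 7 and TsOH·H2O in 2,2,2-trifluoroethanol at room temperature should then give 9.

## Further compounds

F1 | step 10 | [4-(methoxycarbonyl)-3-methoxy-2,5,6-trimethylphenyl]magnesium chloride | COC(=O)c1c(C)c(C)c([Mg]Cl)c(C)c1OC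
F2 | step 10 | dimethyl [4-(methoxycarbonyl)-3-methoxy-2,5,6-trimethylphenyl]boronate | COC(=O)c1c(C)c(C)c(B(OC)OC)c(C)c1OC
F3 | step 10 | methyl 4-hydroxy-2-methoxy-3,5,6-trimethylbenzoate | COC(=O)c1c(C)c(C)c(O)c(C)c1OC
F4 | step 10 | 3,5-diformyl-2,4-bis(methoxymethoxy)-6-methylbenzoyl chloride | Cc1c(C(=O)Cl)c(OCOC)c(C=O)c(OCOC)c1C=O
F5 | step 7 | allyl 2,4-dihydroxy-6-methyl-3,5-bis(morpholin-4-ylmethyl)benzoate | C=CCOC(=O)c1c(C)c(CN2CCOCC2)c(O)c(CN2CCOCC2)c1O
F6 | step 4 | methyl 2-methoxy-3,5,6-trimethyl-4-nitrobenzoate | COC(=O)c1c(C)c(C)c([N+](=O)[O-])c(C)c1OC
F7 | step 4 | methyl 4-amino-2-methoxy-3,5,6-trimethylbenzoate | COC(=O)c1c(C)c(C)c(N)c(C)c1OC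
F8 | step 4 | 4-(methoxycarbonyl)-3-methoxy-2,5,6-trimethylbenzenediazonium tosylate | COC(=O)c1c(C)c(C)c([N+]#N)c(C)c1OC.Cc1ccc(S(=O)(=O)[O-])cc1
F9 | step 5 | methyl 4-(diacetoxyiodanyl)-2-methoxy-3,5,6-trimethylbenzoate | COC(=O)c1c(C)c(C)c(I(OC(C)=O)OC(C)=O)c(C)c1OC
A1 | alternative 1 | methyl 2,4-dihydroxy-3,5,6-trimethylbenzoate | COC(=O)c1c(C)c(C)c(O)c(C)c1O
A2 | alternative 1 | methyl 4,6-dimethyl-3,5,7-trioxooctanoate (mixture of stereoisomers and enol forms) | COC(=O)CC(=O)C(C)C(=O)C(C)C(C)=O
A3 | alternative 2 | methyl 4-(but-2-ynoyloxy)-2-methoxy-3,5,6-trimethylbenzoate | CC#CC(=O)Oc1c(C)c(C)c(C(=O)OC)c(OC)c1C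
A4 | alternative 2 | 1-methoxy-1,3-bis(trimethylsilyloxy)buta-1,3-diene | C=C(O[Si](C)(C)C)C=C(OC)O[Si](C)(C)C
A5 | alternative 2 | methyl 4-(2,4-dihydroxy-6-methylbenzoyloxy)-2-methoxy-3,5,6-trimethylbenzoate | COC(=O)c1c(C)c(C)c(OC(=O)c2c(C)cc(O)cc2O)c(C)c1OC
A6 | alternative 3 | methyl 3-methoxy-5,6-dimethyl-2-oxo-2H-pyran-4-carboxylate | COC(=O)C1=C(OC)C(=O)OC(C)=C1C
A7 | alternative 3 | 1-(triisopropylsilyloxy)propyne | CC#CO[Si](C(C)C)(C(C)C)C(C)C
A8 | alternative 3 | methyl 2-methoxy-3,5,6-trimethyl-4-(triisopropylsilyloxy)benzoate | COC(=O)c1c(C)c(C)c(O[Si](C(C)C)(C(C)C)C(C)C)c(C)c1OC
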